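**Plan**
Ring B is labelled B1 (diaryl ether carbon), B2 (ester oxygen carbon), B3 (CH2OH), B4 (phenol), B5 (lactone carbonyl carbon attached) and B6 (acetal carbon attached); ring A is the methoxy-dimethyl benzoate ring.
Retrosynthesis: the acetate and silyl groups come off last; the phthalide is cut at the lactone C(=O)–O bond and the acetal C–OAc bond, giving a depsidone 5,6-dialdehyde and acetic acid.
The depsidone is then cut at its aryl ester (lactonisation) and its diaryl ether (SNAr), giving a ring A salicylate and a fully substituted ring B ortho-fluorobenzaldehyde made from 2,4,5-trifluorobenzaldehyde (fluorines mark B1, B2 and B4, its formyl is B5, and B3 and B6 are formylated by directed lithiation).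
Forward order: ring B fragment, diaryl ether, seven-membered lactone, dialdehyde, carbene-catalysed closure of the five-membered lactone, deprotection.
The enabling feature is that B5 and B6 carry neighbouring one-carbon groups at acid level (lactone C=O) and aldehyde level (acetal C–H), i.e. an ortho-phthalaldehyde oxidised at one formyl. The single stereocentre (acetal carbon on B6, R) is set by a chiral triazolylidene in a dynamic kinetic acetalisation and is kept as an acetate until the final step.

Key step: step 13

Remark: the free 3-hydroxyphthalide can epimerise through its ring-opened formyl acid; it is assumed that this is slow without base and water, so the centre is carried as the acylal and released only in the last, neutral step.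

**Step 1**
Reactants: 1 2,4,5-trifluorobenzaldehyde
Product: 2 2-(2,4,5-trifluorophenyl)-1,3-dioxolane
Conditions: HOCH2CH2OH, TsOH·H2O (cat.), toluene, reflux, Dean–Stark
Reagents that add atoms: ethylene glycol, OCCO
Why: Acid-catalysed acetalisation with azeotropic removal of water masks the B5 formyl group so that the ring can be metalated.

**Step 2**
Reactants: 2 2-(2,4,5-trifluorophenyl)-1,3-dioxolane
Product: 4 3-(1,3-dioxolan-2-yl)-2,5,6-trifluorobenzaldehyde, via aryllithium 3 (not isolated)
Conditions: LiN(iPr)2, THF, −78 °C; DMF, −78 °C; AcOH quench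
Reagents that add atoms: N,N-dimethylformamide, CN(C)C=O
Why: Directed ortho-metalation removes the B3 proton, which is flanked by two fluorines and is by far the most acidic, and the aryllithium is formylated by DMF before it can lose LiF.

**Step 3**
Reactants: 4 3-(1,3-dioxolan-2-yl)-2,5,6-trifluorobenzaldehyde
Product: 5 2,6-bis(benzyloxy)-3-(1,3-dioxolan-2-yl)-5-fluorobenzaldehyde
Conditions: BnOH (2.3 equiv), Cs2CO3, DMF, 25 to 50 °C
Reagents that add atoms: benzyl alcohol, OCc1ccccc1
Why: Double SNAr replaces only the B2 and B4 fluorines, which are ortho to the new formyl group, while the B1 fluorine is meta to it and stays.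

**Step 4**
Reactants: 5 2,6-bis(benzyloxy)-3-(1,3-dioxolan-2-yl)-5-fluorobenzaldehyde
Product: 6 [2,6-bis(benzyloxy)-3-(1,3-dioxolan-2-yl)-5-fluorophenyl]methanol
Conditions: NaBH4, MeOH–THF, 0 °C
Reagents that add atoms: none
Why: Borohydride reduction turns the B3 aldehyde, which has served as the SNAr activator, into the hydroxymethyl group of the target without touching acetal, fluoride or benzyl ethers.

**Step 5**
Reactants: 6 [2,6-bis(benzyloxy)-3-(1,3-dioxolan-2-yl)-5-fluorophenyl]methanol
Product: 7 {[2,6-bis(benzyloxy)-3-(1,3-dioxolan-2-yl)-5-fluorobenzyl]oxy}triisopropylsilane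
Conditions: iPr3SiCl, imidazole, DMAP (cat.), DMF, 25 °C
Reagents that add atoms: triisopropylsilyl chloride, CC(C)[Si](Cl)(C(C)C)C(C)C
Why: Standard imidazole-mediated silylation of a primary alcohol, with the triisopropylsilyl group chosen to outlast fluoride release, hydrogenolysis and dilute acid in later steps.

**Step 6**
Reactants: 7 {[2,6-bis(benzyloxy)-3-(1,3-dioxolan-2-yl)-5-fluorobenzyl]oxy}triisopropylsilane
Product: 9 3,5-bis(benzyloxy)-6-(1,3-dioxolan-2-yl)-2-fluoro-4-{[(triisopropylsilyl)oxy]methyl}benzaldehyde, via aryllithium 8 (not isolated)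
Conditions: lithium 2,2,6,6-tetramethylpiperidide (from n-BuLi and the amine), THF, −78 °C; DMF, −78 °C; AcOH quench
Reagents that add atoms: N,N-dimethylformamide, CN(C)C=O
Why: Fluorine-directed ortho-lithiation at the only remaining ring proton (B6, between fluorine and acetal) with a hindered amide base that spares the benzylic ether positions, followed by DMF formylation.

**Step 7**
Reactants: 10 methyl 2,4-dihydroxy-3,6-dimethylbenzoate
Product: 11 methyl 2-hydroxy-4-methoxy-3,6-dimethylbenzoate
Conditions: MeI (1.1 equiv), K2CO3, acetone, reflux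
Reagents that add atoms: iodomethane, CI
Why: Williamson methylation takes the 4-hydroxyl, because the 2-hydroxyl is tied up in a hydrogen bond to the ester carbonyl and is much less nucleophilic.

**Step 8**
Reactants: 9 3,5-bis(benzyloxy)-6-(1,3-dioxolan-2-yl)-2-fluoro-4-{[(triisopropylsilyl)oxy]methyl}benzaldehyde; 11 methyl 2-hydroxy-4-methoxy-3,6-dimethylbenzoate
Product: 12 methyl 2-[2,4-bis(benzyloxy)-5-(1,3-dioxolan-2-yl)-6-formyl-3-{[(triisopropylsilyl)oxy]methyl}phenoxy]-4-methoxy-3,6-dimethylbenzoate
Conditions: K2CO3, DMAc, 110 °C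
Reagents that add atoms: none
Why: SNAr of the phenoxide on the ortho-fluorobenzaldehyde, where the ortho formyl group stabilises the Meisenheimer adduct and fluoride is the best leaving group for this crowded diaryl ether.

**Step 9**
Reactants: 12 diaryl ether methyl ester
Product: 13 2-[2,4-bis(benzyloxy)-5-(1,3-dioxolan-2-yl)-6-formyl-3-{[(triisopropylsilyl)oxy]methyl}phenoxy]-4-methoxy-3,6-dimethylbenzoic acid
Conditions: LiI, pyridine, reflux; cold dilute HCl work-up
Reagents that add atoms: none
Why: SN2 dealkylation by iodide at the methyl carbon cleaves the di-ortho-substituted ester without attack at its shielded carbonyl and without the hydroxide that would harm the aldehyde.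

**Step 10**
Reactants: 13 diaryl ether acid
Product: 14 2-[5-(1,3-dioxolan-2-yl)-6-formyl-2,4-dihydroxy-3-{[(triisopropylsilyl)oxy]methyl}phenoxy]-4-methoxy-3,6-dimethylbenzoic acid
Conditions: H2 (1 atm), Pd/C (10 wt %), EtOAc, 25 °C
Reagents that add atoms: none
Why: Hydrogenolysis of the two aryl benzyl ethers at 1 atm should be much faster than reduction of the hindered aryl aldehyde, and acetal and silyl ether are inert under neutral conditions.

**Step 11**
Reactants: 14 dihydroxy acid
Product: 15 7-(1,3-dioxolan-2-yl)-8-hydroxy-3-methoxy-1,4-dimethyl-11-oxo-9-{[(triisopropylsilyl)oxy]methyl}-11H-dibenzo[b,e][1,4]dioxepine-6-carbaldehyde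
Conditions: DCC, DMAP (cat.), CH2Cl2 (0.005 M), 25 °C
Reagents that add atoms: none
Why: Steglich-type carbodiimide lactonisation closes the seven-membered aryl ester, since only the B2 hydroxyl can reach the activated carboxyl and the B4 hydroxyl is remote and hindered.

**Step 12**
Reactants: 15 depsidone acetal
Product: 16 8-hydroxy-3-methoxy-1,4-dimethyl-11-oxo-9-{[(triisopropylsilyl)oxy]methyl}-11H-dibenzo[b,e][1,4]dioxepine-6,7-dicarbaldehyde
Conditions: 2 M aq. HCl–THF (1:4), 25 °C
Reagents that add atoms: water, O
Why: Acid-catalysed hydrolysis of the cyclic acetal frees the B5 formyl group, while the triisopropylsilyl ether and the aryl ester tolerate dilute acid at room temperature.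

**Step 13**
Reactants: 16 depsidone 5,6-dialdehyde; 17 acetic acid
Product: 18 (R)-acetoxyphthalide depsidone (B5 bears the lactone carbonyl, B6 the (R)-CH(OAc) acetal carbon, B4 OH free, B3 CH2OSi(iPr)3)
Conditions: chiral aminoindanol-derived N-mesityl triazolium tetrafluoroborate (10 mol %, enantiomer chosen to give R), 3,3',5,5'-tetra-tert-butyldiphenoquinone (1.2 equiv), AcOH (2.0 equiv), iPr2NEt (1.0 equiv), 4 Å MS, CHCl3, −20 °C
Reagents that add atoms: none
Why: The triazolylidene adds to the B5 formyl group, the Breslow intermediate is oxidised by the diphenoquinone to an acyl azolium, acetate adds reversibly to the neighbouring B6 formyl group, and the hemiacylal alkoxide attacks the acyl azolium and releases the carbene. The closest known reaction type is the carbene-catalysed oxidative dynamic kinetic acetalisation of ortho-phthalaldehydes with carboxylic acids to 3-acyloxyphthalides. The five-membered lactone closes by a 5-exo-trig acyl substitution of the alkoxide oxygen on the acyl azolium carbon. The two hemiacylal alkoxide epimers interconvert quickly and the chiral acyl azolium acylates one of them faster, so the catalyst sets the acetal carbon, which is then fixed as a configurationally stable acylal. The step needs the carbene to oxidise the B5 formyl and not the B6 formyl: B5–CHO has only the small B4 hydroxyl beside it and is activated by its hydrogen bond, B6–CHO is wedged against the twisted ring A ether, and the acetic acid–acetate buffer keeps the B4 phenol protonated so that it does not deactivate B5–CHO. Molecular sieves exclude water so that no racemic free lactol forms.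

**Step 14**
Reactants: 18 (R)-acetoxyphthalide silyl ether
Product: 19 (R)-acetoxyphthalide depsidone with free B3 hydroxymethyl
Conditions: HF·pyridine, pyridine, THF, 0 to 25 °C
Reagents that add atoms: none
Why: Buffered fluoride cleaves the Si–O bond under mildly acidic conditions that leave the acylal, both lactones and the stereocentre untouched.

**Step 15**
Reactants: 19 (R)-acetoxyphthalide depsidone with free B3 hydroxymethyl
Product: 20 target (R)-lactol, CNP0321962.1
Conditions: immobilised Candida antarctica lipase B, n-BuOH, MTBE, 4 Å MS, 25 °C; crystallisation at −20 °C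
Reagents that add atoms: none
Why: Lipase-catalysed alcoholysis attacks the acetyl carbonyl, so the C–O bond at the acetal carbon is not broken and the configuration is retained, and no base or water is present to open the lactol.

**Compound list**
1 | 2,4,5-trifluorobenzaldehyde | O=Cc1cc(F)c(F)cc1F | starting material
2 | 2-(2,4,5-trifluorophenyl)-1,3-dioxolane | Fc1cc(F)c(F)cc1C1OCCO1 | intermediate
3 | [3-(1,3-dioxolan-2-yl)-2,5,6-trifluorophenyl]lithium (not isolated) | [Li]c1c(F)c(C2OCCO2)cc(F)c1F | intermediate
4 | 3-(1,3-dioxolan-2-yl)-2,5,6-trifluorobenzaldehyde | O=Cc1c(F)c(C2OCCO2)cc(F)c1F | intermediate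
5 | 2,6-bis(benzyloxy)-3-(1,3-dioxolan-2-yl)-5-fluorobenzaldehyde | O=Cc1c(OCc2ccccc2)c(C2OCCO2)cc(F)c1OCc1ccccc1 | intermediate
6 | [2,6-bis(benzyloxy)-3-(1,3-dioxolan-2-yl)-5-fluorophenyl]methanol | OCc1c(OCc2ccccc2)c(C2OCCO2)cc(F)c1OCc1ccccc1 | intermediate
7 | {[2,6-bis(benzyloxy)-3-(1,3-dioxolan-2-yl)-5-fluorobenzyl]oxy}triisopropylsilane | CC(C)[Si](OCc1c(OCc2ccccc2)c(C2OCCO2)cc(F)c1OCc1ccccc1)(C(C)C)C(C)C | intermediate
8 | B6-lithio derivative of 7 (not isolated) | CC(C)[Si](OCc1c(OCc2ccccc2)c(C2OCCO2)c([Li])c(F)c1OCc1ccccc1)(C(C)C)C(C)C | intermediate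
9 | 3,5-bis(benzyloxy)-6-(1,3-dioxolan-2-yl)-2-fluoro-4-{[(triisopropylsilyl)oxy]methyl}benzaldehyde | CC(C)[Si](OCc1c(OCc2ccccc2)c(C2OCCO2)c(C=O)c(F)c1OCc1ccccc1)(C(C)C)C(C)C | intermediate
10 | methyl 2,4-dihydroxy-3,6-dimethylbenzoate | COC(=O)c1c(C)cc(O)c(C)c1O | starting material
11 | methyl 2-hydroxy-4-methoxy-3,6-dimethylbenzoate | COC(=O)c1c(C)cc(OC)c(C)c1O | intermediate
12 | methyl 2-[2,4-bis(benzyloxy)-5-(1,3-dioxolan-2-yl)-6-formyl-3-{[(triisopropylsilyl)oxy]methyl}phenoxy]-4-methoxy-3,6-dimethylbenzoate | COC(=O)c1c(C)cc(OC)c(C)c1Oc1c(C=O)c(C2OCCO2)c(OCc2ccccc2)c(CO[Si](C(C)C)(C(C)C)C(C)C)c1OCc1ccccc1 | intermediate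
13 | 2-[2,4-bis(benzyloxy)-5-(1,3-dioxolan-2-yl)-6-formyl-3-{[(triisopropylsilyl)oxy]methyl}phenoxy]-4-methoxy-3,6-dimethylbenzoic acid | OC(=O)c1c(C)cc(OC)c(C)c1Oc1c(C=O)c(C2OCCO2)c(OCc2ccccc2)c(CO[Si](C(C)C)(C(C)C)C(C)C)c1OCc1ccccc1 | intermediate
14 | 2-[5-(1,3-dioxolan-2-yl)-6-formyl-2,4-dihydroxy-3-{[(triisopropylsilyl)oxy]methyl}phenoxy]-4-methoxy-3,6-dimethylbenzoic acid | OC(=O)c1c(C)cc(OC)c(C)c1Oc1c(C=O)c(C2OCCO2)c(O)c(CO[Si](C(C)C)(C(C)C)C(C)C)c1O | intermediate
15 | 7-(1,3-dioxolan-2-yl)-8-hydroxy-3-methoxy-1,4-dimethyl-11-oxo-9-{[(triisopropylsilyl)oxy]methyl}-11H-dibenzo[b,e][1,4]dioxepine-6-carbaldehyde | COc1cc(C)c2c(c1C)Oc1c(OC2=O)c(CO[Si](C(C)C)(C(C)C)C(C)C)c(O)c(C3OCCO3)c1C=O | intermediate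
16 | 8-hydroxy-3-methoxy-1,4-dimethyl-11-oxo-9-{[(triisopropylsilyl)oxy]methyl}-11H-dibenzo[b,e][1,4]dioxepine-6,7-dicarbaldehyde | COc1cc(C)c2c(c1C)Oc1c(OC2=O)c(CO[Si](C(C)C)(C(C)C)C(C)C)c(O)c(C=O)c1C=O | intermediate
17 | acetic acid | CC(=O)O | starting material
18 | (R)-acetoxyphthalide depsidone: furan-1(3H)-one fused at B5/B6 with lactone C=O on B5 and (R)-CH(OAc) on B6, B4 OH, B3 CH2OSi(iPr)3, ring A 3-methoxy-1,4-dimethyl | COc1cc(C)c2c(c1C)Oc1c(c(CO[Si](C(C)C)(C(C)C)C(C)C)c(O)c3c1[C@H](OC(C)=O)OC3=O)OC2=O | intermediate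
19 | (R)-acetoxyphthalide depsidone with free B3 hydroxymethyl | COc1cc(C)c2c(c1C)Oc1c(c(CO)c(O)c3c1[C@H](OC(C)=O)OC3=O)OC2=O | intermediate
20 | CNP0321962.1, (R)-hydroxyphthalide depsidone with B3 CH2OH and B4 OH | COc1cc(C)c2c(c1C)Oc1c(c(CO)c(O)c3c1[C@H](O)OC3=O)OC2=O | target

**Step count**
Total: 15 steps. Longest linear sequence: 14 steps (steps 1 to 6 and 8 to 15, from compound 1).

**Steps most likely to fail**

Step 13. The carbene may add to and oxidise the more electrophilic B6 formyl group instead of the B5 formyl group, which would give the regioisomeric phthalide, or the acylation may discriminate poorly between the two hemiacylal epimers. The fallback sets out from depsidone acetal 15, in which the two one-carbon groups are still chemically distinct. Wittig methylenation (Ph3PCH3Br, KOtBu, THF, 0 °C) would convert the B6 formyl group into a vinyl group, giving the vinyl acetal F1. Dilute HCl in THF would free the B5 aldehyde, giving the vinyl salicylaldehyde F2. Pinnick oxidation (NaClO2, NaH2PO4, 2-methyl-2-butene) would give the vinyl salicylic acid F3. Lemieux–Johnson cleavage (OsO4 cat., NaIO4, 2,6-lutidine) would turn the vinyl group back into the B6 aldehyde, which closes at once onto the B5 acid to give the racemic silyl-protected hydroxyphthalide F4 with unambiguous regiochemistry. Acylative dynamic kinetic resolution of this racemic 3-hydroxyphthalide (Ac2O with a chiral bicyclic imidazole or 4-aminopyridine acyl-transfer catalyst) would bring the route back at acetate 18.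

Step 8. The substitution may stall, because the alkoxy groups ortho and para to the fluorine feed electron density into the Meisenheimer adduct and both partners are di-ortho-substituted; prolonged heating could then erode the aldehyde or the silyl ether. The fallback sets out from ester 11 and fluoroaldehyde 9 and joins the rings in the opposite order. LiI in pyridine would convert 11 into 2-hydroxy-4-methoxy-3,6-dimethylbenzoic acid F5. Hydrogenolysis of 9 (H2, Pd/C, EtOAc) would give 6-(1,3-dioxolan-2-yl)-2-fluoro-3,5-dihydroxy-4-{[(triisopropylsilyl)oxy]methyl}benzaldehyde F6. Carbodiimide esterification (DCC, DMAP cat.) should acylate the less hindered and more acidic B2 hydroxyl next to fluorine, giving the depside F7. K2CO3 in DMF at 60 °C would then close the diaryl ether by intramolecular SNAr, now a seven-membered ring closure onto a fluoride whose ortho oxygen is a less donating acyloxy group, and return the route at depsidone acetal 15.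

Step 15. The liberated lactol may epimerise by ring opening if the enzymatic deacylation is slow, or the lipase may not accept the (R)-acylal. The fallback sets out from dialdehyde 16 and uses an acyl group that is removed without enzyme, base or acid. The key step run with pent-4-enoic acid in place of acetic acid would give the (R)-pent-4-enoyloxyphthalide silyl ether F8. HF·pyridine would remove the silyl group to give the (R)-pent-4-enoyloxyphthalide alcohol F9. N-Iodosuccinimide in THF–water at 0 °C would remove the pentenoyl group by iodolactonisation, which again leaves the acetal C–O bond intact, and give target 20.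

**Further compounds**
F1 | step 13 | depsidone 15 with B6 vinyl in place of B6 formyl (B5 dioxolane kept) | COc1cc(C)c2c(c1C)Oc1c(OC2=O)c(CO[Si](C(C)C)(C(C)C)C(C)C)c(O)c(C3OCCO3)c1C=C
F2 | step 13 | B6-vinyl B5-formyl depsidone | COc1cc(C)c2c(c1C)Oc1c(OC2=O)c(CO[Si](C(C)C)(C(C)C)C(C)C)c(O)c(C=O)c1C=C
F3 | step 13 | B6-vinyl B5-carboxylic acid depsidone | COc1cc(C)c2c(c1C)Oc1c(OC2=O)c(CO[Si](C(C)C)(C(C)C)C(C)C)c(O)c(C(O)=O)c1C=C
F4 | step 13 | racemic hydroxyphthalide depsidone with B3 CH2OSi(iPr)3 | COc1cc(C)c2c(c1C)Oc1c(c(CO[Si](C(C)C)(C(C)C)C(C)C)c(O)c3c1C(O)OC3=O)OC2=O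
F5 | step 8 | 2-hydroxy-4-methoxy-3,6-dimethylbenzoic acid | COc1cc(C)c(C(=O)O)c(O)c1C
F6 | step 8 | 6-(1,3-dioxolan-2-yl)-2-fluoro-3,5-dihydroxy-4-{[(triisopropylsilyl)oxy]methyl}benzaldehyde | O=Cc1c(F)c(O)c(CO[Si](C(C)C)(C(C)C)C(C)C)c(O)c1C1OCCO1
F7 | step 8 | depside: B2 ester of F6 with F5 | COc1cc(C)c(C(=O)Oc2c(F)c(C=O)c(C3OCCO3)c(O)c2CO[Si](C(C)C)(C(C)C)C(C)C)c(O)c1C
F8 | step 15 | (R)-pent-4-enoyloxyphthalide depsidone silyl ether | COc1cc(C)c2c(c1C)Oc1c(c(CO[Si](C(C)C)(C(C)C)C(C)C)c(O)c3c1[C@H](OC(=O)CCC=C)OC3=O)OC2=O
F9 | step 15 | (R)-pent-4-enoyloxyphthalide depsidone with free B3 hydroxymethyl | COc1cc(C)c2c(c1C)Oc1c(c(CO)c(O)c3c1[C@H](OC(=O)CCC=C)OC3=O)OC2=O
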